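Numbering (halimane): ring A = C1, C2, C3, C4, C5, C10, with the C1=C10 alkene and the gem-dimethyl carbon C4. Ring B = C5 to C10, with the C8 methyl and the quaternary C9 (methyl C20 and chain carbon C11). The chain runs C11 to C15 with a methyl on C13, and C15 is esterified to O2 of glycerol.
Retrosynthetic cuts, in order: the C15–O ester bond (acid plus 1,3-disilylated glycerol), C12–C13 (C12 bromide plus (R)-β-butyrolactone), C9–C11 (retro-Claisen to a C1 allylic alcohol with a C9=C10 alkene), C1–C10 (enol triflate plus aldehyde), C9–C20 (α-methylenation) and C3–C4 (conjugate addition to pulegone).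
Enabling feature: the quaternary C9 is bonded directly to C10, an sp2 carbon of the ring A alkene. C1=C10–C9 is therefore an allyl unit carrying C11–C12(=O) on its C9 end, which is a γ,δ-unsaturated carbonyl retron. Running the [3,3] shift backwards puts an oxygen on C1 and the alkene at C9=C10 inside ring B, and ring B with its C8 methyl and with C4 on C5 is the carbon skeleton of pulegone.
Forward order: ring B is bought, ring A is closed at C1–C10 by a nickel/chromium coupling, the chain is planted on C9 by the [3,3] shift and lengthened at C12–C13, and the glycerol ester is made last.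
Stereochemistry: C8 comes from (R)-pulegone and C5 from equilibration to the trans (diequatorial) ketone. A temporary C1 carbinol is set by face-selective hydride reduction and relayed suprafacially to C9. C13 comes from (R)-β-butyrolactone by inversion.
Key step: step 10

Assumption: commercial (R)-(+)-pulegone and (R)-β-butyrolactone are taken as enantiomerically pure, since every stereocentre of the target derives from these two. The central glycerol carbon is not a stereocentre because its two CH2OH arms are identical.

Step 1
Reactants: 1 (R)-(+)-pulegone; 2 2-(2-bromoethyl)-1,3-dioxolane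
Product: 5 (5R)-2-[4-(1,3-dioxolan-2-yl)-2-methylbutan-2-yl]-5-methylcyclohexan-1-one (mixture of epimers at halimane C5), via Grignard reagent 3 (not isolated), via magnesium enolate 4 (not isolated)
Conditions: Mg, THF, 20–25 °C (2 to 3); CuBr·SMe2 (10 mol %), THF/Me2S, −30 °C, then 1, −30 → 0 °C; saturated aq NH4Cl
Reagents that add atoms: none
Why: Copper-catalysed conjugate addition of a Grignard reagent to the s-cis enone of pulegone, the reaction type that gives 8-substituted menthones, forms C3–C4 and the quaternary C4 and leaves C8 untouched, while C5 comes out as a mixture because enolate 4 is protonated unselectively on work-up.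

Step 2
Reactants: 5 conjugate adduct ketone (C5 epimer mixture)
Product: 6 (2S,5R)-2-[4-(1,3-dioxolan-2-yl)-2-methylbutan-2-yl]-5-methylcyclohexan-1-one (trans, menthone-like; halimane 5S,8R)
Conditions: KOH, EtOH/H2O, reflux; chromatography, cis isomer resubmitted
Reagents that add atoms: none
Why: Base-mediated enolisation and reprotonation next to the C10 ketone (thermodynamic epimerisation, as in the isomenthone–menthone equilibrium) should move C5 to the trans arrangement in which the bulky C4 group and the C8 methyl are both equatorial, and the acetal is inert to base.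

Step 3
Reactants: 6 trans ketone
Product: 8 (3R,6S)-2-[(dimethylamino)methyl]-3-methyl-6-[4-(1,3-dioxolan-2-yl)-2-methylbutan-2-yl]cyclohexan-1-one (C9 epimers), via kinetic lithium enolate 7 (not isolated)
Conditions: LiN(i-Pr)2, THF, −78 °C; [Me2N=CH2]I, −78 °C → rt
Reagents that add atoms: dimethylmethyleneiminium iodide, C[N+](C)=C.[I-]
Why: The hindered amide should deprotonate the open C9 methylene rather than the C5 methine shielded by the quaternary C4, and the enolate is aminomethylated in a Mannich reaction with a preformed iminium salt, the new C9 centre being irrelevant because it becomes sp2 in the next step.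

Step 4
Reactants: 8 Mannich base
Product: 10 (3R,6S)-3-methyl-2-methylidene-6-[4-(1,3-dioxolan-2-yl)-2-methylbutan-2-yl]cyclohexan-1-one, via trimethylammonium iodide 9 (not isolated)
Conditions: MeI, Et2O, rt; then aq NaHCO3, CH2Cl2, rt
Reagents that add atoms: none
Why: Exhaustive methylation followed by Hofmann-type β-elimination of a Mannich base is the standard entry to α-methylene ketones, and bicarbonate is too weak to epimerise C5 or to move the double bond into the ring toward C8.

Step 5
Reactants: 10 α-methylene ketone
Product: 12 (3R,6S)-6-[4-(1,3-dioxolan-2-yl)-2-methylbutan-2-yl]-2,3-dimethylcyclohex-1-en-1-yl trifluoromethanesulfonate, via tetrasubstituted lithium enolate 11 (not isolated)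
Conditions: LiBH(s-Bu)3, THF, −78 °C; PhNTf2, −78 °C → rt; H2O
Reagents that add atoms: N-phenylbis(trifluoromethanesulfonimide), O=S(=O)(N(c1ccccc1)S(=O)(=O)C(F)(F)F)C(F)(F)F
Why: The β-unsubstituted enone, locked s-cis, should take hydride from the bulky borohydride at C20 (conjugate reduction) to give only the C9=C10 enolate, and O-sulfonylation with the triflimide then fixes a double bond position that direct enolisation of a 2-methyl ketone could not guarantee.

Step 6
Reactants: 12 enol triflate acetal
Product: 13 (3R,6S)-2,3-dimethyl-6-(2-methyl-5-oxopentan-2-yl)cyclohex-1-en-1-yl trifluoromethanesulfonate (C10 triflate, C1 aldehyde)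
Conditions: 1 M HCl, THF, rt
Reagents that add atoms: water, O
Why: Acid-catalysed acetal hydrolysis frees the C1 aldehyde while the electron-poor enol triflate, which resists aqueous acid, stays intact.

Step 7
Reactants: 13 enol triflate aldehyde
Product: 14 (4aS,7R)-4,4,7,8-tetramethyl-1,2,3,4,4a,5,6,7-octahydronaphthalen-1-ol (halimane C1 alcohol with C9=C10 alkene; both C1 epimers)
Conditions: CrCl2 (6 equiv), NiCl2 (2 mol %), degassed DMF (0.01 M), rt → 50 °C; H2O
Reagents that add atoms: none
Why: The intramolecular Nozaki–Hiyama–Kishi reaction (insertion of zerovalent nickel into the C10–O bond, then transfer to chromium) turns C10 into a nucleophile that tolerates and attacks only the tethered aldehyde, closing ring A in a 6-exo-trig mode at high dilution, and C1 need not be controlled because step 8 erases it.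

Step 8
Reactants: 14 bicyclic allylic alcohol (C1 epimers)
Product: 15 (4aS,7R)-4,4,7,8-tetramethyl-3,4,4a,5,6,7-hexahydronaphthalen-1(2H)-one (C1 ketone conjugated with C9=C10)
Conditions: n-Pr4N[RuO4] (5 mol %), N-methylmorpholine N-oxide, 4 Å molecular sieves, CH2Cl2, rt
Reagents that add atoms: none
Why: The neutral Ley–Griffith oxidation should merge both C1 epimers into one enone without ionising the acid-sensitive allylic alcohol and without enolising toward the γ-position C8.

Step 9
Reactants: 15 bicyclic enone
Product: 16 (1S,4aS,7R)-4,4,7,8-tetramethyl-1,2,3,4,4a,5,6,7-octahydronaphthalen-1-ol (axial hydroxyl on the face of H5)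
Conditions: LiBH(s-Bu)3, THF, −78 °C; H2O
Reagents that add atoms: none
Why: In this 1,2-reduction of a β,β-disubstituted enone, ring A sits in the chair with H5 axial, so the bulky trialkylborohydride should avoid the axial hydrogens on C3 and C5 and approach equatorially from the face opposite H5, leaving the hydroxyl axial on the H5 face (1S), which is also the epimer free of allylic 1,3-strain with the C9 methyl, and any 1R alcohol is separated and returned to step 8.

Step 10
Reactants: 16 (1S)-allylic alcohol
Product: 19 ethyl (5S,8R,9R)-13,14,15,16-tetranorhalim-1(10)-en-12-oate, via mixed orthoester 17 (not isolated), via ketene acetal 18 (not isolated)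
Conditions: MeC(OEt)3 (excess, as solvent), EtCO2H (5 mol %), 140 °C, EtOH distilled off
Reagents that add atoms: triethyl orthoacetate, CC(OCC)(OCC)OCC
Why: Acid-catalysed exchange of one ethoxy group gives mixed orthoester 17, loss of ethanol gives ketene acetal 18, and 18 undergoes a concerted suprafacial [3,3]-sigmatropic shift over O–C1–C10=C9 in which C9–C11 forms while C1–O breaks and the alkene moves from C9=C10 to C1=C10. The closest known reaction type is the Johnson orthoester Claisen rearrangement of 2-alkylidenecycloalkanols and 3-substituted cyclohexenols, an established route to all-carbon quaternary centres by 1,3-chirality transfer. No ring is closed, only a six-membered cyclic transition state is passed, and chair or boat makes no stereochemical difference because the migrating terminus is an unsubstituted CH2. The one new stereocentre, C9, is controlled by the C1 carbinol centre, since the short O–C tether lets the ketene acetal carbon reach C9 only on the face that carries the C1 oxygen, the face of H5, which gives 9R with C11 axial on ring B and cis to the equatorial C8 methyl. The step needs complete facial selectivity at C9 and rearrangement in preference to elimination: the first is secured by the intramolecular delivery and by allylic 1,3-strain with the C9 methyl, which holds the C1–O bond axial and aligned with the π orbitals, and the second by using only a trace of weak acid and removing ethanol continuously.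

Step 11
Reactants: 19 ethyl ester
Product: 20 (5S,8R,9R)-13,14,15,16-tetranorhalim-1(10)-en-12-ol
Conditions: LiAlH4, Et2O, 0 °C; H2O
Reagents that add atoms: none
Why: Hydride reduction of an ester to the primary alcohol is routine, and the isolated trisubstituted alkene and all stereocentres are inert to it.

Step 12
Reactants: 20 primary alcohol
Product: 21 (5S,8R,9R)-12-bromo-13,14,15,16-tetranorhalim-1(10)-ene
Conditions: CBr4, PPh3, CH2Cl2, 0 °C
Reagents that add atoms: carbon tetrabromide, BrC(Br)(Br)Br
Why: The Appel bromination activates the primary hydroxyl and displaces it with bromide at the unhindered C12 under essentially neutral conditions, so neither the alkene nor the neighbouring quaternary centre is disturbed.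

Step 13
Reactants: 21 C12 bromide; 22 (R)-β-butyrolactone
Product: 24 (5S,8R,9R,13R)-halim-1(10)-en-15-oic acid, via Grignard reagent 23 (not isolated)
Conditions: Mg, THF, 40 °C (21 to 23); slow addition to 22 (1.5 equiv), CuBr·SMe2 (10 mol %), THF/Me2S, −30 → 0 °C; 1 M HCl
Reagents that add atoms: none
Why: Copper-catalysed alkyl–oxygen opening of a β-lactone by a Grignard reagent, known for β-propiolactone and β-butyrolactone, is a backside displacement at the methyl-bearing carbon with inversion, so (R)-22 should deliver C13 as in the target (again called R because C14 now outranks C12), and slow addition of 23 to lactone plus catalyst keeps uncatalysed carbonyl attack low.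

Step 14
Reactants: 25 glycerol
Product: 26 1,3-bis(tert-butyldimethylsilyloxy)propan-2-ol
Conditions: TBSCl (2.0 equiv), imidazole, DMF, 0 °C
Reagents that add atoms: tert-butyldimethylsilyl chloride, CC(C)(C)[Si](C)(C)Cl
Why: The bulky silyl chloride reacts faster with the two primary hydroxyls than with the secondary one (steric selectivity of silyl ether formation), which leaves O2 free.

Step 15
Reactants: 24 halimenoic acid; 26 1,3-disilylated glycerol
Product: 27 1,3-bis(tert-butyldimethylsilyloxy)propan-2-yl (5S,8R,9R,13R)-halim-1(10)-en-15-oate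
Conditions: 1-ethyl-3-(3-dimethylaminopropyl)carbodiimide hydrochloride (EDC·HCl), DMAP (catalytic), CH2Cl2, 0 °C → rt
Reagents that add atoms: none
Why: The Steglich esterification (carbodiimide activation with DMAP acyl transfer) joins the acid to the secondary alcohol under mild conditions that cannot affect C13, which is not α to the carbonyl.

Step 16
Reactants: 27 bis-silyl 2-glyceryl ester
Product: 28 1,3-dihydroxypropan-2-yl (5S,8R,9R,13R)-halim-1(10)-en-15-oate (CNP0174907.2)
Conditions: HF·pyridine, pyridine, THF, 0 °C; pH 7 phosphate buffer; chromatography on boric acid-impregnated silica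
Reagents that add atoms: none
Why: Fluoride-driven cleavage of the two primary silyl ethers with pyridine-buffered HF stays cold and only faintly acidic, the regime in which 2-acylglycerols migrate most slowly, and the neutral work-up with borate-treated silica should keep the acyl group on O2.

Compound list
1 | (R)-(+)-pulegone, (5R)-5-methyl-2-(propan-2-ylidene)cyclohexan-1-one | C[C@@H]1CCC(=C(C)C)C(=O)C1 | starting material
2 | 2-(2-bromoethyl)-1,3-dioxolane | BrCCC1OCCO1 | starting material
3 | [2-(1,3-dioxolan-2-yl)ethyl]magnesium bromide | Br[Mg]CCC1OCCO1 | intermediate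
4 | bromomagnesium C5=C10 enolate of the conjugate adduct (8R) | C[C@@H]1CCC(C(C)(C)CCC2OCCO2)=C(O[Mg]Br)C1 | intermediate
5 | (5R)-2-[4-(1,3-dioxolan-2-yl)-2-methylbutan-2-yl]-5-methylcyclohexan-1-one, epimers at halimane C5 | C[C@@H]1CCC(C(C)(C)CCC2OCCO2)C(=O)C1 | intermediate
6 | (2S,5R)-2-[4-(1,3-dioxolan-2-yl)-2-methylbutan-2-yl]-5-methylcyclohexan-1-one (trans) | O=C1C[C@H](C)CC[C@H]1C(C)(C)CCC2OCCO2 | intermediate
7 | kinetic lithium enolate of 6 (C9=C10) | [Li]OC1=C[C@H](C)CC[C@H]1C(C)(C)CCC2OCCO2 | intermediate
8 | (3R,6S)-2-[(dimethylamino)methyl]-3-methyl-6-[4-(1,3-dioxolan-2-yl)-2-methylbutan-2-yl]cyclohexan-1-one, C9 epimers | O=C1C(CN(C)C)[C@H](C)CC[C@H]1C(C)(C)CCC2OCCO2 | intermediate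
9 | trimethylammonium iodide of 8 | O=C1C(C[N+](C)(C)C)[C@H](C)CC[C@H]1C(C)(C)CCC2OCCO2.[I-] | intermediate
10 | (3R,6S)-3-methyl-2-methylidene-6-[4-(1,3-dioxolan-2-yl)-2-methylbutan-2-yl]cyclohexan-1-one | O=C1C(=C)[C@H](C)CC[C@H]1C(C)(C)CCC2OCCO2 | intermediate
11 | tetrasubstituted lithium enolate (C9=C10, C9 methyl) | [Li]OC1=C(C)[C@H](C)CC[C@H]1C(C)(C)CCC2OCCO2 | intermediate
12 | (3R,6S)-6-[4-(1,3-dioxolan-2-yl)-2-methylbutan-2-yl]-2,3-dimethylcyclohex-1-en-1-yl trifluoromethanesulfonate | CC1=C(OS(=O)(=O)C(F)(F)F)[C@H](C(C)(C)CCC2OCCO2)CC[C@H]1C | intermediate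
13 | (3R,6S)-2,3-dimethyl-6-(2-methyl-5-oxopentan-2-yl)cyclohex-1-en-1-yl trifluoromethanesulfonate | CC1=C(OS(=O)(=O)C(F)(F)F)[C@H](C(C)(C)CCC=O)CC[C@H]1C | intermediate
14 | (4aS,7R)-4,4,7,8-tetramethyl-1,2,3,4,4a,5,6,7-octahydronaphthalen-1-ol, C1 epimers | CC1=C2C(O)CCC(C)(C)[C@@H]2CC[C@H]1C | intermediate
15 | (4aS,7R)-4,4,7,8-tetramethyl-3,4,4a,5,6,7-hexahydronaphthalen-1(2H)-one | CC1=C2C(=O)CCC(C)(C)[C@@H]2CC[C@H]1C | intermediate
16 | (1S,4aS,7R)-4,4,7,8-tetramethyl-1,2,3,4,4a,5,6,7-octahydronaphthalen-1-ol (OH axial, cis to H5) | CC1=C2[C@@H](O)CCC(C)(C)[C@@H]2CC[C@H]1C | intermediate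
17 | mixed diethyl orthoacetate of 16 | CC1=C2[C@@H](OC(C)(OCC)OCC)CCC(C)(C)[C@@H]2CC[C@H]1C | intermediate
18 | ethyl ketene acetal of 16 | CC1=C2[C@@H](OC(=C)OCC)CCC(C)(C)[C@@H]2CC[C@H]1C | intermediate
19 | ethyl (5S,8R,9R)-13,14,15,16-tetranorhalim-1(10)-en-12-oate | CCOC(=O)C[C@@]1(C)C2=CCCC(C)(C)[C@@H]2CC[C@H]1C | intermediate
20 | (5S,8R,9R)-13,14,15,16-tetranorhalim-1(10)-en-12-ol | OCC[C@@]1(C)C2=CCCC(C)(C)[C@@H]2CC[C@H]1C | intermediate
21 | (5S,8R,9R)-12-bromo-13,14,15,16-tetranorhalim-1(10)-ene | BrCC[C@@]1(C)C2=CCCC(C)(C)[C@@H]2CC[C@H]1C | intermediate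
22 | (R)-β-butyrolactone, (4R)-4-methyloxetan-2-one | C[C@@H]1CC(=O)O1 | starting material
23 | C12 Grignard reagent from 21 | Br[Mg]CC[C@@]1(C)C2=CCCC(C)(C)[C@@H]2CC[C@H]1C | intermediate
24 | (5S,8R,9R,13R)-halim-1(10)-en-15-oic acid | C[C@H](CC[C@@]1(C)C2=CCCC(C)(C)[C@@H]2CC[C@H]1C)CC(=O)O | intermediate
25 | glycerol | OCC(O)CO | starting material
26 | 1,3-bis(tert-butyldimethylsilyloxy)propan-2-ol | OC(CO[Si](C)(C)C(C)(C)C)CO[Si](C)(C)C(C)(C)C | intermediate
27 | 1,3-bis(tert-butyldimethylsilyloxy)propan-2-yl (5S,8R,9R,13R)-halim-1(10)-en-15-oate | C[C@H](CC[C@@]1(C)C2=CCCC(C)(C)[C@@H]2CC[C@H]1C)CC(=O)OC(CO[Si](C)(C)C(C)(C)C)CO[Si](C)(C)C(C)(C)C | intermediate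
28 | 1,3-dihydroxypropan-2-yl (5S,8R,9R,13R)-halim-1(10)-en-15-oate (CNP0174907.2) | C[C@H](CC[C@@]1(C)C2=CCCC(C)(C)[C@@H]2CC[C@H]1C)CC(=O)OC(CO)CO | target

Total step count: 16. Longest linear sequence: 15 steps (steps 1 to 13, 15 and 16, from pulegone). Step 14 is a one-step side branch.

The three steps most likely to fail:

**The rearrangement of step 10.** At 140 °C the doubly activated allylic C1–O bond may ionise and lose water or ethanol to dienes before the crowded C9–C11 bond can form.
- The fallback sets out from 16 and comes back at 20.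
- It makes the ketene acetal by deprotonating a preformed ester instead of by acid-catalysed exchange (Ireland–Claisen rearrangement), so no acid and no strong heating are involved.
- Alcohol 16 is acetylated (Ac2O, DMAP, pyridine) to the (1S)-allylic acetate F1.
- LiN(i-Pr)2 with Me3SiCl/Et3N in THF at −78 °C gives the trimethylsilyl ketene acetal F2.
- Between room temperature and 65 °C, F2 should rearrange, with the same suprafacial delivery from the C1 oxygen face, to the trimethylsilyl ester F3.
- Aqueous work-up gives the C12 carboxylic acid F4, and LiAlH4 in Et2O reduces it to 20.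

**The ring closure of step 7.** Nickel may insert only slowly into the hindered, fully substituted C10–O triflate bond, so that the free aldehyde is lost to pinacol coupling or reduction by the divalent chromium salt.
- The fallback sets out from 13 and comes back at 15.
- It closes ring A at C1–C2 by a Dieckmann condensation. C1 is brought in as carbon monoxide and the former aldehyde carbon is expelled afterwards.
- Pinnick oxidation (NaClO2, NaH2PO4, 2-methyl-2-butene, t-BuOH/H2O) gives the triflate carboxylic acid F5.
- MeI and K2CO3 in DMF give the triflate methyl ester F6.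
- Palladium-catalysed methoxycarbonylation of the enol triflate (Pd(OAc)2, 1,3-bis(diphenylphosphino)propane, CO, MeOH, Et3N, DMF, 70 °C) gives the enoate diester F7.
- KOt-Bu in THF closes the six-membered ring to the bicyclic β-keto ester F8.
- Krapcho dealkoxycarbonylation (LiCl, wet DMSO, 150 °C) gives 15. C5 and C8 are not touched at any point.

**The lactone opening of step 13.** The organomagnesium reagent may attack the lactone carbonyl, or deprotonate the lactone and trigger β-elimination, instead of substituting at the secondary carbon. Incomplete inversion would also erode C13.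
- The fallback sets out from 21 and comes back at 24.
- It forms C12–C13 by conjugate addition to an sp2 carbon and sets C13 with an auxiliary instead of the chiral pool.
- (R)-4-Phenyl-1,3-oxazolidin-2-one is N-acylated (n-BuLi, (E)-crotonyl chloride, THF, −78 °C) to the (R)-N-crotonoyl imide F9.
- Grignard reagent 23, made from 21 as in step 13, is added with CuBr·SMe2 (1 equiv) in THF/Me2S at −40 °C to F9.
- The magnesium-chelated s-cis conformer of F9 should be attacked on the face away from the phenyl group, giving the (13R)-imide adduct F10.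
- LiOH/H2O2 in THF/H2O at 0 °C removes the auxiliary and gives 24.

Further compounds
F1 | step 10 | (1S)-allylic acetate of 16 | CC1=C2[C@@H](OC(C)=O)CCC(C)(C)[C@@H]2CC[C@H]1C
F2 | step 10 | trimethylsilyl ketene acetal of F1 | CC1=C2[C@@H](OC(=C)O[Si](C)(C)C)CCC(C)(C)[C@@H]2CC[C@H]1C
F3 | step 10 | trimethylsilyl (5S,8R,9R)-13,14,15,16-tetranorhalim-1(10)-en-12-oate | C[Si](C)(C)OC(=O)C[C@@]1(C)C2=CCCC(C)(C)[C@@H]2CC[C@H]1C
F4 | step 10 | (5S,8R,9R)-13,14,15,16-tetranorhalim-1(10)-en-12-oic acid | OC(=O)C[C@@]1(C)C2=CCCC(C)(C)[C@@H]2CC[C@H]1C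
F5 | step 7 | 4-[(1S,4R)-3,4-dimethyl-2-(trifluoromethylsulfonyloxy)cyclohex-2-en-1-yl]-4-methylpentanoic acid | CC1=C(OS(=O)(=O)C(F)(F)F)[C@H](C(C)(C)CCC(=O)O)CC[C@H]1C
F6 | step 7 | methyl ester of F5 | CC1=C(OS(=O)(=O)C(F)(F)F)[C@H](C(C)(C)CCC(=O)OC)CC[C@H]1C
F7 | step 7 | methyl (3R,6S)-6-(5-methoxy-2-methyl-5-oxopentan-2-yl)-2,3-dimethylcyclohex-1-ene-1-carboxylate | CC1=C(C(=O)OC)[C@H](C(C)(C)CCC(=O)OC)CC[C@H]1C
F8 | step 7 | methyl (4aS,7R)-4,4,7,8-tetramethyl-1-oxo-1,2,3,4,4a,5,6,7-octahydronaphthalene-2-carboxylate (C2 unassigned) | CC1=C2C(=O)C(C(=O)OC)CC(C)(C)[C@@H]2CC[C@H]1C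
F9 | step 13 | (4R)-3-[(E)-but-2-enoyl]-4-phenyl-1,3-oxazolidin-2-one | C1OC(=O)N(C(=O)/C=C/C)[C@@H]1c2ccccc2
F10 | step 13 | (4R)-3-[(5S,8R,9R,13R)-halim-1(10)-en-15-oyl]-4-phenyl-1,3-oxazolidin-2-one | C[C@H](CC[C@@]1(C)C2=CCCC(C)(C)[C@@H]2CC[C@H]1C)CC(=O)N(C(=O)OC3)[C@@H]3c4ccccc4
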